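**Plan**
1. Numbering (cembrane): C1 is the carbinol carbon bearing isopropyl. The ring then runs C2=C3, C4(OH)Me, C5, C6=C7, C8(OH)Me, C9, C10 (CH–O), C11=C12, C13, C14 and back to C1. C20 is the lactone C=O, ring A the 14-membered carbocycle and ring B the butenolide.
2. Enabling feature: the inner alkene carbons C7 and C11 are bridged only by C8–C9–C10, and the two C–O bonds on that bridge are syn. Cutting C11=C12 and C6=C7 and joining C7 to C11 folds the segment into cis-1-methylcyclopent-2-ene-1,4-diol (temporary ring C), which masks both alkene termini and holds C8 and C10 on one small ring.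
3. Further cuts: ester O–C20 (acid 14 plus diol 17). Within 14 the cuts are C4–C5 (allylboration), C2=C3 (Wittig), C13–C14 (radical allylation) and C1–O (epoxidation).
4. Forward: the chain from C20/C12 to C6 is grown linearly and esterified with ring C. One ruthenium operation then opens ring C, closes ring B at C11=C12 and closes ring A at C6=C7. Desilylation ends the route.
5. Stereochemistry: C1 comes from Sharpless epoxidation, C4 from chiral-diol-catalysed allylboration, C10 from commercial (R)-4-silyloxycyclopentenone, and C8 from anti addition of MeLi on that ring. The 2E alkene comes from the Wittig step, 6E from thermodynamic control next to quaternary C8, and 11Z from the five-membered ring.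

Key step: step 16

Assumption: (R)-3,3'-dibromo-BINOL is taken to deliver allyl to the ketone face that gives the (R)-carbinol when the alkenyl arm acts as the large group, as with aryl methyl ketones. If a test on 11 shows the opposite sense, the equally available (S)-catalyst is used.

Step 1
Reactants: 1 3-methylbutanal
Product: 2 3-methyl-2-methylenebutanal (2-isopropylacrolein)
Conditions: 37% aq. HCHO, pyrrolidine (10 mol%), EtCO2H (10 mol%), i-PrOH, 45 °C
Reagents that add atoms: formaldehyde, C=O
Why: Organocatalytic Mannich condensation–elimination (α-methylenation of an aldehyde), in which the enamine of 1 adds to the formaldehyde iminium ion and amine loss gives the 2-substituted acrolein without creating a stereocentre.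

Step 2
Reactants: 2 3-methyl-2-methylenebutanal
Product: 3 3-methyl-2-methylenebutan-1-ol
Conditions: NaBH4, CeCl3·7H2O, MeOH, 0 °C
Reagents that add atoms: none
Why: Luche reduction should give clean 1,2-reduction of the enal to the 2-substituted allylic alcohol.

Step 3
Reactants: 3 3-methyl-2-methylenebutan-1-ol
Product: 4 (S)-(2-isopropyloxiran-2-yl)methanol
Conditions: Ti(OiPr)4 (10 mol%), L-(+)-DIPT (12 mol%), t-BuOOH, 4 Å MS, CH2Cl2, −20 °C
Reagents that add atoms: tert-butyl hydroperoxide, CC(C)(C)OO
Why: Sharpless asymmetric epoxidation of a 2-substituted allylic alcohol, in which the L-(+)-tartrate complex delivers oxygen in the same sense as for 2-methylprop-2-en-1-ol and so fixes C1 as (S).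

Step 4
Reactants: 4 (S)-(2-isopropyloxiran-2-yl)methanol
Product: 5 (S)-2-(iodomethyl)-3-methylbutane-1,2-diol
Conditions: LiI, AcOH, THF, 0 °C → rt
Reagents that add atoms: lithium iodide, [Li+].[I-]
Why: Halohydrin formation by SN2 attack of iodide on the unhindered CH2 (C14) of the acid-activated 2,2-disubstituted epoxide, which leaves the C1–O bond and the configuration untouched.

Step 5
Reactants: 5 (S)-2-(iodomethyl)-3-methylbutane-1,2-diol
Product: 6 bis(triethylsilyl) ether of 5, (S)-configured
Conditions: TESOTf (2.5 equiv), 2,6-lutidine, CH2Cl2, −78 → 0 °C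
Reagents that add atoms: triethylsilyl triflate, CC[Si](CC)(CC)OS(=O)(=O)C(F)(F)F
Why: Silyl triflate silylation is strong enough for the hindered tertiary C1–OH, and the weak base should not re-close the epoxide.

Step 6
Reactants: 7 ethyl 2-(bromomethyl)acrylate
Product: 8 ethyl 2-[(phenylsulfonyl)methyl]acrylate
Conditions: PhSO2Na, MeOH, reflux
Reagents that add atoms: sodium benzenesulfinate, [Na+].[O-]S(=O)c1ccccc1
Why: S-alkylation of the sulfinate by the allylic bromide (SN2 and SN2' give the same product) furnishes the radical allyl-transfer reagent.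

Step 7
Reactants: 6 bis(triethylsilyl) ether of 5; 8 ethyl 2-[(phenylsulfonyl)methyl]acrylate (excess)
Product: 9 ethyl (S)-6-methyl-2-methylene-5-(triethylsilyloxy)-5-[(triethylsilyloxy)methyl]heptanoate
Conditions: (Bu3Sn)2, hν (sunlamp), benzene, 40 °C
Reagents that add atoms: none
Why: Keck-type fragmentation radical allylation, in which Bu3Sn• abstracts iodine, the C14 radical (which, unlike a C14 organometal, cannot lose the β-silyloxy group) adds to the acrylate CH2, and β-scission of PhSO2• regenerates the 1,1-disubstituted alkene, forming C13–C14 without touching C1.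

Step 8
Reactants: 9 ethyl (S)-6-methyl-2-methylene-5-(triethylsilyloxy)-5-[(triethylsilyloxy)methyl]heptanoate
Product: 10 ethyl (S)-5-formyl-6-methyl-2-methylene-5-(triethylsilyloxy)heptanoate
Conditions: (COCl)2, DMSO, CH2Cl2, −78 → −30 °C; Et3N, → rt
Reagents that add atoms: none
Why: Swern oxidation run directly on the silyl ether, in which the chlorosulfonium salt attacks only the primary O–Si bond while the tertiary TES ether survives, and the aldehyde has no α-hydrogen and cannot epimerise.

Step 9
Reactants: 10 ethyl (S)-5-formyl-6-methyl-2-methylene-5-(triethylsilyloxy)heptanoate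
Product: 11 ethyl (S,E)-5-isopropyl-2-methylene-8-oxo-5-(triethylsilyloxy)non-6-enoate
Conditions: Ph3P=CHC(O)CH3, BHT (trace), toluene, 100 °C
Reagents that add atoms: 1-(triphenylphosphoranylidene)propan-2-one, CC(=O)C=P(c1ccccc1)(c1ccccc1)c1ccccc1
Why: Wittig olefination with a stabilised ylide should give the E-enone (C2=C3), and the ylide is too weak a nucleophile to add to the 2-alkylacrylate.

Step 10
Reactants: 11 ethyl (S,E)-5-isopropyl-2-methylene-8-oxo-5-(triethylsilyloxy)non-6-enoate
Product: 12 ethyl (5S,6E,8R)-8-hydroxy-5-isopropyl-8-methyl-2-methylene-5-(triethylsilyloxy)undeca-6,10-dienoate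
Conditions: 2-allyl-1,3,2-dioxaborinane (1.5 equiv), (R)-3,3'-Br2-BINOL (10 mol%), t-BuOH (2 equiv), toluene, rt
Reagents that add atoms: 2-allyl-1,3,2-dioxaborinane, C=CCB1OCCCO1
Why: Chiral-diol-catalysed asymmetric allylboration of a methyl alkenyl ketone through a closed chair transition state, in which the boron-bound diol distinguishes methyl from the large alkenyl arm and sets C4 (R) under catalyst control, while the ester and acrylate are inert to the boronate.

Step 11
Reactants: 12 ethyl (5S,6E,8R)-8-hydroxy-5-isopropyl-8-methyl-2-methylene-5-(triethylsilyloxy)undeca-6,10-dienoate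
Product: 13 ethyl (5S,6E,8R)-5-isopropyl-8-methyl-2-methylene-5,8-bis(triethylsilyloxy)undeca-6,10-dienoate
Conditions: TESOTf, 2,6-lutidine, CH2Cl2, −78 → 0 °C
Reagents that add atoms: triethylsilyl triflate, CC[Si](CC)(CC)OS(=O)(=O)C(F)(F)F
Why: Silyl triflate silylation of the tertiary allylic C4–OH under non-ionising, buffered conditions.

Step 12
Reactants: 13 ethyl (5S,6E,8R)-5-isopropyl-8-methyl-2-methylene-5,8-bis(triethylsilyloxy)undeca-6,10-dienoate
Product: 14 (5S,6E,8R)-5-isopropyl-8-methyl-2-methylene-5,8-bis(triethylsilyloxy)undeca-6,10-dienoic acid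
Conditions: LiOH, THF/H2O, 40 °C; then dilute HCl to pH 4
Reagents that add atoms: lithium hydroxide, [Li+].[OH-]
Why: Saponification of the ethyl 2-alkylacrylate, which the tertiary TES ethers tolerate, and the C1 silyl ether blocks δ-lactone formation.

Step 13
Reactants: 15 (R)-4-[(tert-butyldimethylsilyl)oxy]cyclopent-2-en-1-one
Product: 16 (1S,4R)-4-[(tert-butyldimethylsilyl)oxy]-1-methylcyclopent-2-en-1-ol (O-substituents cis)
Conditions: MeLi, Et2O, −78 °C; then H2O
Reagents that add atoms: methyllithium, [Li]C
Why: 1,2-Addition of MeLi to the enone from the ring face anti to the C10 silyloxy group places the new C8–OH cis to C10–O, so C8 is set by C10 through ring C.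

Step 14
Reactants: 16 (1S,4R)-4-[(tert-butyldimethylsilyl)oxy]-1-methylcyclopent-2-en-1-ol
Product: 17 (1S,4R)-1-methylcyclopent-2-ene-1,4-diol (cis)
Conditions: TBAF, THF, 0 °C → rt
Reagents that add atoms: none
Why: Fluoride desilylation avoids the acid that would ionise the allylic alcohols.

Step 15
Reactants: 14 (5S,6E,8R)-5-isopropyl-8-methyl-2-methylene-5,8-bis(triethylsilyloxy)undeca-6,10-dienoic acid; 17 (1S,4R)-1-methylcyclopent-2-ene-1,4-diol (1.5 equiv)
Product: 18 (1R,4S)-4-hydroxy-4-methylcyclopent-2-en-1-yl ester of 14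
Conditions: DCC, DMAP (20 mol%), CH2Cl2, 0 °C → rt
Reagents that add atoms: none
Why: Steglich esterification acylates the secondary allylic C10–OH and not the tertiary C8–OH, with retention at C10 because the C–O bond is not broken.

Step 16
Reactants: 18 (1R,4S)-4-hydroxy-4-methylcyclopent-2-en-1-yl ester of 14
Product: 20 (1S,2E,4R,6E,8S,10R)-8-hydroxy-1,4-bis(triethylsilyloxy)cembra-2,6,11-trien-20,10-olide, via ring-rearranged butenolide triene 19 (not isolated)
Conditions: second-generation Hoveyda–Grubbs catalyst RuCl2(H2IMes)(=CH-C6H4-2-OiPr) (2 × 10 mol%), 1,4-benzoquinone (20 mol%), toluene (2 mM), C2H4 (1 atm), 80 °C; then Ar sparge, dilution to 0.5 mM, 110 °C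
Reagents that add atoms: none
Why: Proposed new method: Ru=CH2, sustained by ethylene, opens the weakly strained C7=C11 alkene of ring C reversibly, and of the two open alkylidenes the one at C11 is drained irreversibly by metathesis with the ester-tethered C12=CH2, which forms C11=C12 and leaves C7 as a vinyl group (19); once ethylene is purged, the alkylidene formed at the unhindered C6 allyl terminus closes onto this vinyl group and expels ethylene. The closest known reaction types are ring-rearrangement metathesis of cyclopent-2-enyl allyl or styrenyl ethers under ethylene, ring-closing metathesis of allylic 2-alkylacrylates to 3-alkylbutenolides, and ring-expansion metathesis that splices a cycloalkene into an acyclic diene; what is new is their union on an unstrained cyclopentenyl 2-alkylacrylate. Ring B closes as a five-membered, ester-tethered ring closure and so can only hold a Z alkene, while ring A closes end to end as a 14-membered macrocyclic ring closure at high dilution, preorganised by the rigid butenolide and the E-C2=C3 unit. No stereocentre is created: C8 and C10 keep the cis relation set on ring C because no bond to either carbon is broken, and the new C6=C7 alkene should be E under the thermodynamic control of a second-generation catalyst because C7 carries the fully substituted C8. The step needs the catalyst to ignore C2=C3 (shielded by the fully substituted C1 and C4) and the finished butenolide (trisubstituted, electron-poor), and it needs the parasitic C7/C11 ring closure to be harmless, which it is here because that closure only regenerates 18. The alkylidene at C7 has no comparable exit (only a seven-membered lactone with a hindered trisubstituted alkene), dimers through the allyl terminus stay metathesis-active and re-enter the manifold, and the free C8–OH should speed up metathesis at C7.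

Step 17
Reactants: 20 (1S,2E,4R,6E,8S,10R)-8-hydroxy-1,4-bis(triethylsilyloxy)cembra-2,6,11-trien-20,10-olide
Product: 21 (1S,2E,4R,6E,8S,10R)-1,4,8-trihydroxycembra-2,6,11-trien-20,10-olide (target)
Conditions: HF·pyridine, excess pyridine, THF, 0 °C → rt
Reagents that add atoms: none
Why: Buffered fluoride desilylation should remove both tertiary TES ethers without ionising the tertiary allylic alcohols and without the base that could epimerise C10 of the butenolide.

**Compound list**
1 | 3-methylbutanal | CC(C)CC=O | starting material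
2 | 3-methyl-2-methylenebutanal | CC(C)C(=C)C=O | intermediate
3 | 3-methyl-2-methylenebutan-1-ol | CC(C)C(=C)CO | intermediate
4 | (S)-(2-isopropyloxiran-2-yl)methanol | CC(C)[C@]1(CO)CO1 | intermediate
5 | (S)-2-(iodomethyl)-3-methylbutane-1,2-diol | CC(C)[C@](O)(CO)CI | intermediate
6 | bis(triethylsilyl) ether of 5 | CC(C)[C@](O[Si](CC)(CC)CC)(CO[Si](CC)(CC)CC)CI | intermediate
7 | ethyl 2-(bromomethyl)acrylate | C=C(CBr)C(=O)OCC | starting material
8 | ethyl 2-[(phenylsulfonyl)methyl]acrylate | C=C(CS(=O)(=O)c1ccccc1)C(=O)OCC | intermediate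
9 | ethyl (S)-6-methyl-2-methylene-5-(triethylsilyloxy)-5-[(triethylsilyloxy)methyl]heptanoate | CC(C)[C@](O[Si](CC)(CC)CC)(CO[Si](CC)(CC)CC)CCC(=C)C(=O)OCC | intermediate
10 | ethyl (S)-5-formyl-6-methyl-2-methylene-5-(triethylsilyloxy)heptanoate | CC(C)[C@](O[Si](CC)(CC)CC)(C=O)CCC(=C)C(=O)OCC | intermediate
11 | ethyl (S,E)-5-isopropyl-2-methylene-8-oxo-5-(triethylsilyloxy)non-6-enoate | CC(C)[C@](O[Si](CC)(CC)CC)(/C=C/C(C)=O)CCC(=C)C(=O)OCC | intermediate
12 | ethyl (5S,6E,8R)-8-hydroxy-5-isopropyl-8-methyl-2-methylene-5-(triethylsilyloxy)undeca-6,10-dienoate | CC(C)[C@](O[Si](CC)(CC)CC)(/C=C/[C@](C)(O)CC=C)CCC(=C)C(=O)OCC | intermediate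
13 | ethyl (5S,6E,8R)-5-isopropyl-8-methyl-2-methylene-5,8-bis(triethylsilyloxy)undeca-6,10-dienoate | CC(C)[C@](O[Si](CC)(CC)CC)(/C=C/[C@](C)(O[Si](CC)(CC)CC)CC=C)CCC(=C)C(=O)OCC | intermediate
14 | (5S,6E,8R)-5-isopropyl-8-methyl-2-methylene-5,8-bis(triethylsilyloxy)undeca-6,10-dienoic acid | CC(C)[C@](O[Si](CC)(CC)CC)(/C=C/[C@](C)(O[Si](CC)(CC)CC)CC=C)CCC(=C)C(=O)O | intermediate
15 | (R)-4-[(tert-butyldimethylsilyl)oxy]cyclopent-2-en-1-one | O=C1C[C@@H](O[Si](C)(C)C(C)(C)C)C=C1 | starting material
16 | (1S,4R)-4-[(tert-butyldimethylsilyl)oxy]-1-methylcyclopent-2-en-1-ol | O[C@@]1(C)C[C@@H](O[Si](C)(C)C(C)(C)C)C=C1 | intermediate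
17 | (1S,4R)-1-methylcyclopent-2-ene-1,4-diol (cis) | O[C@@]1(C)C[C@@H](O)C=C1 | intermediate
18 | (1R,4S)-4-hydroxy-4-methylcyclopent-2-en-1-yl ester of 14 | CC(C)[C@](O[Si](CC)(CC)CC)(/C=C/[C@](C)(O[Si](CC)(CC)CC)CC=C)CCC(=C)C(=O)O[C@@H]1C[C@](C)(O)C=C1 | intermediate
19 | (R)-5-[(S)-2-hydroxy-2-methylbut-3-en-1-yl]-3-[(3S,4E,6R)-3-isopropyl-6-methyl-3,6-bis(triethylsilyloxy)nona-4,8-dien-1-yl]furan-2(5H)-one | C=C[C@@](C)(O)C[C@@H]1C=C(CC[C@](O[Si](CC)(CC)CC)(C(C)C)/C=C/[C@](C)(O[Si](CC)(CC)CC)CC=C)C(=O)O1 | intermediate
20 | (1S,2E,4R,6E,8S,10R)-8-hydroxy-1,4-bis(triethylsilyloxy)cembra-2,6,11-trien-20,10-olide | CC(C)[C@]1(O[Si](CC)(CC)CC)/C=C/[C@](C)(O[Si](CC)(CC)CC)C/C=C/[C@@](C)(O)C[C@@H]2C=C(CC1)C(=O)O2 | intermediate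
21 | (1S,2E,4R,6E,8S,10R)-1,4,8-trihydroxycembra-2,6,11-trien-20,10-olide | CC(C)[C@]1(O)/C=C/[C@](C)(O)C/C=C/[C@@](C)(O)C[C@@H]2C=C(CC1)C(=O)O2 | target

**Count**
Total: 17 steps. Longest linear sequence: 14 steps (1–5, 7–12, 15–17).

**Three steps most likely to fail**

1. Step 16.
- What may go wrong: opening of the hindered, weakly strained cyclopentene may be slow. Re-closure of ring C may outrun capture by the 1,1-disubstituted acrylate. The catalyst may decay, or the allyl termini may oligomerise before ring A closes.
- Fallback idea: known chemistry only. Ring C is given up, C6=C7 is made before the C11 vinyl group exists, and the carbocycle is reached by contraction of a macrolactone.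
- Course: the fallback sets out from 13. Cross-metathesis with methyl vinyl ketone (second-generation Hoveyda–Grubbs catalyst, CH2Cl2, 40 °C) should give the E-configured methyl enone F1. Allylboration as in step 10, but with (S)-3,3'-Br2-BINOL, should give the C8 (S)-carbinol F2. OsO4 (cat.)/NMO followed by NaIO4, acting on the only unhindered terminal alkene, should give the β-hydroxy aldehyde F3. Ligand-controlled Nozaki–Hiyama–Kishi vinylation (vinyl iodide, CrCl2, NiCl2 cat., chiral sulfonamide ligand) should give the syn-diol F4. LiOH should then give the seco acid F5. Shiina macrolactonisation (2-methyl-6-nitrobenzoic anhydride, DMAP, high dilution) at the only secondary hydroxyl should give the 15-membered macrolactone F6.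
- Return: transannular ring-closing metathesis (second-generation Grubbs catalyst, toluene, 80 °C) is a reaction type established for butenolide-bridged macrocarbocycles. It forms C11=C12 and returns to the route at 20.

2. Step 10.
- What may go wrong: addition may be slow, because the alkenyl arm of the ketone ends in a fully substituted carbon. Facial selectivity may be eroded by the uncatalysed background allylboration.
- Fallback: face control at the ketone is abandoned in favour of separation. It sets out from 11. Indium-mediated Barbier allylation (allyl bromide, In metal, THF/H2O) is chemoselective for the ketone. Because C1 is already fixed, it should give two diastereomers, so 12 can be separated by chromatography from its C4 epimer F7. The route is rejoined at 12.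

3. Step 7.
- What may go wrong: the radical chain may be inefficient. The neopentyl-type C14 radical may add slowly, and it may also add to the acrylate of the product.
- Fallback: C–C bond formation and methylenation are separated. It sets out from 6. Giese addition of the same radical (Bu3SnH, AIBN, benzene, 80 °C, slow addition) to the doubly activated acceptor ethyl 2-(diethoxyphosphoryl)acrylate should give the α-phosphono ester F8. Horner–Wadsworth–Emmons methylenation (aq. HCHO, K2CO3) then returns to the route at 9.

**Further compounds**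
F1 | step 16 | ethyl (5S,6E,8R,10E)-5-isopropyl-8-methyl-2-methylene-12-oxo-5,8-bis(triethylsilyloxy)trideca-6,10-dienoate | CC(C)[C@](O[Si](CC)(CC)CC)(/C=C/[C@](C)(O[Si](CC)(CC)CC)C/C=C/C(C)=O)CCC(=C)C(=O)OCC
F2 | step 16 | ethyl (5S,6E,8R,10E,12S)-12-hydroxy-5-isopropyl-8,12-dimethyl-2-methylene-5,8-bis(triethylsilyloxy)pentadeca-6,10,14-trienoate | CC(C)[C@](O[Si](CC)(CC)CC)(/C=C/[C@](C)(O[Si](CC)(CC)CC)C/C=C/[C@@](C)(O)CC=C)CCC(=C)C(=O)OCC
F3 | step 16 | ethyl (5S,6E,8R,10E,12S)-12-hydroxy-5-isopropyl-8,12-dimethyl-2-methylene-14-oxo-5,8-bis(triethylsilyloxy)tetradeca-6,10-dienoate | CC(C)[C@](O[Si](CC)(CC)CC)(/C=C/[C@](C)(O[Si](CC)(CC)CC)C/C=C/[C@@](C)(O)CC=O)CCC(=C)C(=O)OCC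
F4 | step 16 | ethyl (5S,6E,8R,10E,12S,14R)-12,14-dihydroxy-5-isopropyl-8,12-dimethyl-2-methylene-5,8-bis(triethylsilyloxy)hexadeca-6,10,15-trienoate | CC(C)[C@](O[Si](CC)(CC)CC)(/C=C/[C@](C)(O[Si](CC)(CC)CC)C/C=C/[C@@](C)(O)C[C@@H](O)C=C)CCC(=C)C(=O)OCC
F5 | step 16 | (5S,6E,8R,10E,12S,14R)-12,14-dihydroxy-5-isopropyl-8,12-dimethyl-2-methylene-5,8-bis(triethylsilyloxy)hexadeca-6,10,15-trienoic acid | CC(C)[C@](O[Si](CC)(CC)CC)(/C=C/[C@](C)(O[Si](CC)(CC)CC)C/C=C/[C@@](C)(O)C[C@@H](O)C=C)CCC(=C)C(=O)O
F6 | step 16 | 15-membered macrolactone of F5 closed at the C10 hydroxyl (C10 vinyl, C12 exo-methylene, C8–OH free) | CC(C)[C@]1(O[Si](CC)(CC)CC)/C=C/[C@](C)(O[Si](CC)(CC)CC)C/C=C/[C@@](C)(O)C[C@H](C=C)OC(=O)C(=C)CC1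
F7 | step 10 | ethyl (5S,6E,8S)-8-hydroxy-5-isopropyl-8-methyl-2-methylene-5-(triethylsilyloxy)undeca-6,10-dienoate (C4 epimer of 12) | CC(C)[C@](O[Si](CC)(CC)CC)(/C=C/[C@@](C)(O)CC=C)CCC(=C)C(=O)OCC
F8 | step 7 | ethyl (5S)-2-(diethoxyphosphoryl)-6-methyl-5-(triethylsilyloxy)-5-[(triethylsilyloxy)methyl]heptanoate (both epimers at C-2) | CC(C)[C@](O[Si](CC)(CC)CC)(CO[Si](CC)(CC)CC)CCC(C(=O)OCC)P(=O)(OCC)OCC
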